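Oxolane numbering O1, C2 (syringyl), C3 (CH2O‑feruloyl), C4 (guaiacylmethyl), C5 (CH2) is used throughout, also for open‑chain and bicyclic precursors.

## The problem

The target is a monocyclic lignan ester: one oxolane ring carries a syringyl group at C2, the feruloyloxymethyl group at C3 and a guaiacylmethyl group at C4, and C5 is an unsubstituted OCH2 carbon. The three contiguous stereocentres are (2S,3R,4R), that is 2,3‑trans and 3,4‑cis. The two carbon substituents at C3 and C4 therefore sit on the same face, an arrangement that cannot be reached by equilibration. C2 and C3 can be set together in an open‑chain aldol bond formation, but C4 has no functional handle of its own and must be controlled from C3. C2 is benzylic and bound to the ring oxygen, so with an electron‑rich aryl group it ionises under acid and is cleaved by hydrogenolysis; its arene has to be switched off electronically for most of the route. The three free phenols are oxidation‑prone, and the (E)‑cinnamate ester tolerates neither hydroxide nor catalytic hydrogenation, so the ester must be made last, after every basic and reductive step. The enabling feature is the pairing of C5 with the C4 side chain: C5 is formaldehyde bound to O1, and the exocyclic carbon on C4 is a benzylic position whose cation the guaiacyl ring stabilises. An O1=CH2 oxocarbenium ion can therefore add to a styrene at C4, and the carboxyl‑level carbon on C3 is placed to capture the cation as a cis‑fused γ‑lactone that is later removed by hydrogenolysis.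

## Retrosynthesis

**Ester C–O bond.** The bond between the C3 CH2O group and the feruloyl carbonyl is cut first, giving triol 23 and ferulic acid 24. This is the only cut that keeps the base‑ and hydrogen‑sensitive cinnamate out of all earlier steps. The forward reaction must esterify one primary alcohol in the presence of three phenols, which a Mitsunobu reaction can do because the carboxylic acid is the only strongly acidic partner.

**Functional group changes at C3 and on the syringyl ring.** Triol 23 is traced through tosylate alcohol 22 to acid 21. The tosylate is the electronic switch that protects C2, and the carboxyl group is what a lactone leaves behind. The forward steps are a borane reduction that spares the sulfonate and a hydroxide cleavage of the sulfonate, done while nothing base‑labile is present.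

**Benzylic C–O bond (reconnection).** The CH2 of the guaiacylmethyl group in 21 is reconnected to the carboxyl oxygen, giving furofuranone 19. A benzylic ester C–O bond is the easiest bond in the molecule to cleave by hydrogenolysis, and the benzyl ether on the guaiacyl oxygen falls in the same operation. The gain is that the 3,4‑cis relation is no longer a selectivity question, since a bicyclo[3.3.0] lactone can only be cis‑fused. The forward step must cleave the lactone C–O bond and leave C2–O1 intact.

**C4–C5 and the lactone C–O bond (key disconnection).** Both bonds of 19 are cut together, which leads to the isomeric 1,3‑dioxan‑4‑one 16. The neighbouring cuts are weaker for this target: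
- Cutting O1–C2 would need an ionisable, electron‑rich syringyl group and would set C2 by thermodynamics only.
- Cutting C3–C4 or C2–C3 leaves one relative configuration to a transition‑state preference.
- The chosen cut uses the unsubstituted C5, so no stereocentre arises at the electrophile, and the one formed at C4 is policed by the lactone.

The precursor has one ring and only the two aldol centres. The forward reaction must open the acetal toward O1, form the C–C bond at the internal styrene carbon and let the carboxylate capture the cation.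

**Acetal.** Dioxanone 16 is cut at the two acetal C–O bonds to hydroxy acid 14 and paraformaldehyde 15. The forward step is an acetalisation mild enough not to ionise the product.

**C2–C3 bond.** Acid 14 comes from imide 12, which is cut at the aldol bond into acyl oxazolidinone 7 and aldehyde 9. The syn‑aldol sets both centres with auxiliary control, and syn maps onto 2,3‑trans in the oxolane. The forward reaction must take the boron dienolate 10 at its α‑carbon and tolerate the tosylate.

**Fragments.** Imide 7 is the N‑acyl derivative of auxiliary 5 and styrylacetic acid 4. Acid 4 is cut at the aryl–alkene bond (Mizoroki–Heck reaction) into bromide 2 and but‑3‑enoic acid 3. Bromide 2 is the benzyl ether of phenol 1, and aldehyde 9 is the tosylate of syringaldehyde 8.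

## Roads not taken

**Alternative 1:** The skeleton is cut at the C4–CH2Ar bond and at C2–C3 on an alkyne template, and no ring is formed.
- Forward step: the magnesium alkoxide of the monosilylated butynediol A2 directs anti addition of the benzylic Grignard reagent A3. The alkenylmetal is passed to zinc with ZnCl2 and added to the silylated syringaldehyde A4 under a chiral amino alcohol, giving ene‑diol A1.
- Merits: the whole carbon skeleton is assembled from three simple pieces in one flask, which is clearly shorter than the seven steps that lead to 16.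
- Weak points: only the carbinol centre is set, by reagent control on a hindered alkenylzinc species in the presence of magnesium salts that favour a racemic background addition. As drawn, that carbinol maps onto C2 with the wrong sense unless the ring closure inverts it. C3 and C4 must then come from hydrogenation of a tetrasubstituted alkene in a 2,5‑dihydrofuran. Syn delivery gives 3,4‑cis, but hydrogen arrives anti to the C2 aryl group and so places the C3 substituent cis to it, the wrong 2,3‑relation. No group on a stereocentre can direct the catalyst to the other face.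
- Comparison: this road wins on convergence and on using only known reaction types. The chosen plan ties each of the three centres to a firm control element (auxiliary for C2 and C3, ring fusion for C4).

**Alternative 2:** The ring is cut at C3–C4.
- Forward step: the trivalent titanium reagent Cp2TiCl opens the terminal epoxide of the epoxy coniferyl ether A6 to a C3 radical. The radical adds 5‑exo to the alkene, and the benzylic radical is reduced and protonated, giving the bis‑silylated core A5.
- Merits: the reaction type is established for oxolane lignans. It delivers the ring, the CH2OH group and the ArCH2 group at their final oxidation levels in one step. A5 has a free primary alcohol and silyl‑protected phenols, so the ester could be made by ordinary acylation and the phenols freed by fluoride at the end. That endgame is safer than the one chosen here, which has to esterify in the presence of three free phenols.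
- Weak points: C3 and C4 are both set in one radical transition state. The 2,3‑trans relation is secure, but the 3,4‑cis relation rests on a chair‑like preference that favours it without excluding the C4 epimer. A6 must be made enantiopure, typically by a resolution that discards half the material. The benzylic radical can also end as an alkene.
- Comparison: this road is shorter after the key step and less speculative. The chosen plan offers enforced 3,4‑cis and auxiliary‑derived absolute configuration.

**Alternative 3:** The ring is cut at C2–C3.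
- Forward step: Rh2(OAc)4 decomposes the α‑diazo lactone A8, and the carbenoid inserts 1,5 into the benzylic ether C–H bond, giving the cis‑fused furofuranone A7.
- Merits: A7 is the same kind of bicycle as 19, so 3,4‑cis is enforced in the same way and the endgame is shared. The ring‑forming event is a known one on this ring system, which the cascade chosen here is not. The silyl ethers would also allow esterification before phenol release.
- Weak points: the centre created is C2, and its configuration is decided in the insertion. Such insertions tend to place the new aryl group on the concave face, which corresponds to 2,3‑cis. Correcting it by acid would ionise the very bond that has to survive. A8 needs an enantiopure trans‑disubstituted butyrolactone and a diazo transfer onto a weakly acidic lactone, which makes the approach longer. The electron‑rich arenes also offer the carbenoid competing addition sites.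
- Comparison: the chosen plan fixes C2 in the aldol step before any ring exists, and pays for that with a cyclisation that is less proven.

Key step: step 8

Assumption: the target SMILES is read as the (2S,3R,4R)‑oxolane (2,3‑trans, 3,4‑cis).

## Route

Step 1
Reactants: 1 4‑bromo‑2‑methoxyphenol
Product: 2 1‑(benzyloxy)‑4‑bromo‑2‑methoxybenzene
Conditions: BnBr, K2CO3, acetone, reflux
Reagents that add atoms: benzyl bromide, BrCc1ccccc1
Why: Williamson ether synthesis on a phenoxide; the benzyl ether keeps the guaiacyl oxygen electron‑releasing, as the cation chemistry of step 8 requires, and is removed by hydrogen in step 9.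

Step 2
Reactants: 2 1‑(benzyloxy)‑4‑bromo‑2‑methoxybenzene; 3 but‑3‑enoic acid
Product: 4 (E)‑4‑[4‑(benzyloxy)‑3‑methoxyphenyl]but‑3‑enoic acid
Conditions: Pd(OAc)2 (3 mol %), P(o‑tol)3 (9 mol %), Et3N, MeCN, 85 °C; then 1 M HCl
Reagents that add atoms: none
Why: Mizoroki–Heck reaction; zerovalent palladium inserts into the C–Br bond, the aryl group adds to the terminal alkene carbon, and β‑hydride elimination gives the (E)‑alkene conjugated with the arene, the acid being carried as its ammonium salt.

Step 3
Reactants: 4 (E)‑4‑[4‑(benzyloxy)‑3‑methoxyphenyl]but‑3‑enoic acid; 5 (S)‑4‑benzyl‑1,3‑oxazolidin‑2‑one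
Product: 7 (S)‑4‑benzyl‑3‑[(E)‑4‑(4‑benzyloxy‑3‑methoxyphenyl)but‑3‑enoyl]‑1,3‑oxazolidin‑2‑one, via mixed pivalic anhydride 6 (not isolated)
Conditions: PivCl, Et3N, THF, −20 °C; then LiCl, 5, −20 °C to rt
Reagents that add atoms: none
Why: N‑acylation of an Evans oxazolidinone through a mixed anhydride with LiCl and amine base; no strong base is used, and the alkene stays where it is because conjugation with the electron‑rich arene is the more stable position.

Step 4
Reactants: 8 syringaldehyde (4‑hydroxy‑3,5‑dimethoxybenzaldehyde)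
Product: 9 4‑formyl‑2,6‑dimethoxyphenyl 4‑methylbenzenesulfonate (O‑tosylsyringaldehyde)
Conditions: TsCl, Et3N, DMAP (cat.), CH2Cl2, 0 °C to rt
Reagents that add atoms: tosyl chloride, Cc1ccc(cc1)S(Cl)(=O)=O
Why: sulfonylation of a phenol; the tosylate makes the syringyl ring electron‑poor, so its benzylic C–O bond resists ionisation and hydrogenolysis later, and it survives LiOOH, Lewis acid and borane.

Step 5
Reactants: 7 (S)‑4‑benzyl‑3‑[(E)‑4‑(4‑benzyloxy‑3‑methoxyphenyl)but‑3‑enoyl]‑1,3‑oxazolidin‑2‑one; 9 O‑tosylsyringaldehyde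
Product: 12 (S)‑4‑benzyl‑3‑[(2S,3S)‑2‑[(E)‑2‑(4‑benzyloxy‑3‑methoxyphenyl)ethenyl]‑3‑hydroxy‑3‑(3,5‑dimethoxy‑4‑tosyloxyphenyl)propanoyl]‑1,3‑oxazolidin‑2‑one, via dibutylboron enolate 10 (not isolated), via boron aldolate 11 (not isolated)
Conditions: Bu2BOTf, iPr2NEt, CH2Cl2, −78 to 0 °C; then 9, −78 to 0 °C; then pH 7 buffer, MeOH, 30% H2O2, 0 °C
Reagents that add atoms: none
Why: Evans syn‑aldol reaction; the (Z)‑boron dienolate 10 reacts at its α‑carbon through a Zimmerman–Traxler chair on the face away from the benzyl group of the (S)‑auxiliary, which sets (2S,3S). These two centres become C3 and C2 of the oxolane, and syn in the chain becomes 2,3‑trans in the ring.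

Step 6
Reactants: 12 the syn‑aldol imide
Product: 14 (2S,3S)‑2‑[(E)‑2‑(4‑benzyloxy‑3‑methoxyphenyl)ethenyl]‑3‑hydroxy‑3‑(3,5‑dimethoxy‑4‑tosyloxyphenyl)propanoic acid, via peroxy acid 13 (not isolated)
Conditions: LiOH, 30% H2O2, THF–H2O (3:1), 0 °C; then aq. Na2SO3; then 1 M HCl
Reagents that add atoms: hydrogen peroxide, OO
Why: LiOOH cleavage of an N‑acyl oxazolidinone; hydroperoxide attacks the exocyclic carbonyl at 0 °C faster than retro‑aldol or α‑epimerisation can occur, sulfite reduces the peroxy acid 13 while it is still an unreactive anion, and auxiliary 5 is recovered.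

Step 7
Reactants: 14 the (2S,3S)‑hydroxy acid; 15 paraformaldehyde
Product: 16 (5S,6S)‑5‑[(E)‑2‑(4‑benzyloxy‑3‑methoxyphenyl)ethenyl]‑6‑(3,5‑dimethoxy‑4‑tosyloxyphenyl)‑1,3‑dioxan‑4‑one (5,6‑cis)
Conditions: (CH2O)n, PPTS (10 mol %), benzene, reflux, Dean–Stark trap
Reagents that add atoms: none
Why: acid‑catalysed acetalisation of a β‑hydroxy acid to a 1,3‑dioxan‑4‑one with azeotropic removal of water; the weak pyridinium acid should close the acetal at oxygen without ionising it again, and no stereocentre is touched.

Step 8
Reactants: 16 the cis‑5,6‑disubstituted 1,3‑dioxan‑4‑one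
Product: 19 (3S,3aR,6S,6aS)‑3‑(4‑benzyloxy‑3‑methoxyphenyl)‑6‑(3,5‑dimethoxy‑4‑tosyloxyphenyl)tetrahydro‑1H,3H‑furo[3,4‑c]furan‑1‑one, via oxocarbenium ion 17 (not isolated), via benzylic cation 18 (not isolated)
Conditions: Me3SiOTf (0.3 equiv), CH2Cl2, −78 to −20 °C; then aq. NaHCO3
Reagents that add atoms: none
Why: Proposed new method: Me3SiOTf silylates the ring carbonyl of 16 and the acyl O–CH2 bond breaks, because a silyl carboxylate is a far better leaving group than the benzylic alkoxide, so the oxocarbenium ion 17 sits on O1 (the known Lewis‑acid opening of 1,3‑dioxan‑4‑ones). The alkene carbon attached to C3 then adds to the O1=CH2 carbon and forms C4–C5, a Prins cyclisation of the kind known for (E)‑styryl oxocarbenium ions; this closes the oxolane in a five‑membered mode that is exo for the alkene and endo for the C=O+ unit and leaves the p‑benzyloxybenzyl cation 18. The silyl ester oxygen captures that cation and closes the γ‑lactone, a five‑membered closure with both former alkene carbons in the ring (as in halolactonisation of 4‑arylbut‑3‑enoic acids), and Me3Si+ is released, so the step is an acid‑catalysed isomerisation. The closest known reaction types are Prins cyclisation ended by an internal oxygen nucleophile and acetal substitution of dioxanones by π‑nucleophiles; their union with carboxylate capture is the untested part. The new centre at C4 (C3a of 19) is controlled by the ring fusion: only the cation whose benzylic carbon is cis to the C3 carboxyl can lactonise, the transition state leading to it holds the carboxyl oxygen anti to the incoming CH2 across the alkene so that capture can assist bond formation, and the trans cation can return by Grob‑type retro‑Prins cleavage or by loss and return of the C4 proton. The lactone benzylic centre follows from anti addition across the (E)‑alkene (aryl on the convex face) and is erased in step 9, while C2 and C3 come unchanged from the aldol. The step needs ionisation at the acetal only, which the tosylate secures by disfavouring a cation at C2; it also needs C–C bond formation at the internal alkene carbon instead of a 2‑oxonia‑Cope shift through the terminal one, which the p‑benzyloxy group secures by polarising the styrene.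

Step 9
Reactants: 19 the Bn/Ts‑protected diaryl furofuranone
Product: 21 (2S,3S,4R)‑2‑(3,5‑dimethoxy‑4‑tosyloxyphenyl)‑4‑(4‑hydroxy‑3‑methoxybenzyl)oxolane‑3‑carboxylic acid, via phenolic lactone 20 (not isolated)
Conditions: H2 (1 atm), 10% Pd/C, EtOAc–AcOH (9:1), rt
Reagents that add atoms: none
Why: catalytic hydrogenolysis; the aryl benzyl ether goes first, and the lactone C–O bond, an ester leaving group on a p‑hydroxybenzyl carbon, follows, while the tosylate‑deactivated C2–O1 ether and the aryl sulfonate are much slower. The centre that is lost is the sacrificial one; C2, C3 and C4 are untouched.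

Step 10
Reactants: 21 the oxolane‑3‑carboxylic acid
Product: 22 4‑[(2S,3R,4R)‑3‑(hydroxymethyl)‑4‑(4‑hydroxy‑3‑methoxybenzyl)oxolan‑2‑yl]‑2,6‑dimethoxyphenyl 4‑methylbenzenesulfonate
Conditions: BH3·SMe2, THF, 0 °C to rt; then MeOH
Reagents that add atoms: none
Why: borane reduction of a carboxylic acid; BH3 reduces CO2H selectively in the presence of the aryl sulfonate and the ring ether, and the phenol is only converted to a borate that methanol cleaves.

Step 11
Reactants: 22 the tosylate alcohol
Product: 23 4‑[(2S,3R,4R)‑3‑(hydroxymethyl)‑4‑(4‑hydroxy‑3‑methoxybenzyl)oxolan‑2‑yl]‑2,6‑dimethoxyphenol (5′‑methoxylariciresinol)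
Conditions: KOH, MeOH–H2O (4:1), 65 °C; then 1 M HCl to pH 5
Reagents that add atoms: none
Why: alkaline hydrolysis of an aryl sulfonate by attack of hydroxide at sulfur; nothing else in 22 is base‑labile, which is why the tosylate is removed before the cinnamate is introduced.

Step 12
Reactants: 23 5′‑methoxylariciresinol; 24 (E)‑ferulic acid
Product: 25 [(2S,3R,4R)‑2‑(4‑hydroxy‑3,5‑dimethoxyphenyl)‑4‑(4‑hydroxy‑3‑methoxybenzyl)oxolan‑3‑yl]methyl (E)‑3‑(4‑hydroxy‑3‑methoxyphenyl)prop‑2‑enoate
Conditions: PPh3, DIAD, THF, 0 °C to rt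
Reagents that add atoms: none
Why: Mitsunobu esterification; the carboxylic acid is by far the most acidic partner, so its carboxylate displaces the activated primary alcohol while the phenols stay free, a chemoselectivity that is established for phenolic acids and primary alcohols. The CH2O carbon is not a stereocentre and no base or hydrogen follows.

## Compound list

1 | 4‑bromo‑2‑methoxyphenol | COc1cc(Br)ccc1O | starting material
2 | 1‑(benzyloxy)‑4‑bromo‑2‑methoxybenzene | COc1cc(Br)ccc1OCc1ccccc1 | intermediate
3 | but‑3‑enoic acid | C=CCC(=O)O | starting material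
4 | (E)‑4‑[4‑(benzyloxy)‑3‑methoxyphenyl]but‑3‑enoic acid | OC(=O)C/C=C/c1ccc(OCc2ccccc2)c(OC)c1 | intermediate
5 | (S)‑4‑benzyl‑1,3‑oxazolidin‑2‑one | O=C1N[C@@H](Cc2ccccc2)CO1 | starting material
6 | mixed anhydride of 4 with pivalic acid | CC(C)(C)C(=O)OC(=O)C/C=C/c1ccc(OCc2ccccc2)c(OC)c1 | intermediate
7 | (S)‑4‑benzyl‑3‑[(E)‑4‑(4‑benzyloxy‑3‑methoxyphenyl)but‑3‑enoyl]‑1,3‑oxazolidin‑2‑one | O=C(C/C=C/c1ccc(OCc2ccccc2)c(OC)c1)N1C(=O)OC[C@@H]1Cc1ccccc1 | intermediate
8 | syringaldehyde | COc1cc(C=O)cc(OC)c1O | starting material
9 | 4‑formyl‑2,6‑dimethoxyphenyl 4‑methylbenzenesulfonate | COc1cc(C=O)cc(OC)c1OS(=O)(=O)c1ccc(C)cc1 | intermediate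
10 | dibutylboron (Z)‑enolate of 7 | CCCCB(CCCC)O/C(=C\C=C\c1ccc(OCc2ccccc2)c(OC)c1)N1C(=O)OC[C@@H]1Cc1ccccc1 | intermediate
11 | O‑dibutylboryl aldolate of 12 | O=C([C@@H](/C=C/c1ccc(OCc2ccccc2)c(OC)c1)[C@H](OB(CCCC)CCCC)c1cc(OC)c(OS(=O)(=O)c2ccc(C)cc2)c(OC)c1)N1C(=O)OC[C@@H]1Cc1ccccc1 | intermediate
12 | (S)‑4‑benzyl‑3‑[(2S,3S)‑2‑[(E)‑2‑(4‑benzyloxy‑3‑methoxyphenyl)ethenyl]‑3‑hydroxy‑3‑(3,5‑dimethoxy‑4‑tosyloxyphenyl)propanoyl]‑1,3‑oxazolidin‑2‑one | O=C([C@@H](/C=C/c1ccc(OCc2ccccc2)c(OC)c1)[C@H](O)c1cc(OC)c(OS(=O)(=O)c2ccc(C)cc2)c(OC)c1)N1C(=O)OC[C@@H]1Cc1ccccc1 | intermediate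
13 | peroxy acid corresponding to 14 | OOC(=O)[C@@H](/C=C/c1ccc(OCc2ccccc2)c(OC)c1)[C@H](O)c1cc(OC)c(OS(=O)(=O)c2ccc(C)cc2)c(OC)c1 | intermediate
14 | (2S,3S)‑2‑[(E)‑2‑(4‑benzyloxy‑3‑methoxyphenyl)ethenyl]‑3‑hydroxy‑3‑(3,5‑dimethoxy‑4‑tosyloxyphenyl)propanoic acid | OC(=O)[C@@H](/C=C/c1ccc(OCc2ccccc2)c(OC)c1)[C@H](O)c1cc(OC)c(OS(=O)(=O)c2ccc(C)cc2)c(OC)c1 | intermediate
15 | paraformaldehyde (written as its formaldehyde unit) | C=O | starting material
16 | (5S,6S)‑5‑[(E)‑2‑(4‑benzyloxy‑3‑methoxyphenyl)ethenyl]‑6‑(3,5‑dimethoxy‑4‑tosyloxyphenyl)‑1,3‑dioxan‑4‑one | O=C1OCO[C@H](c2cc(OC)c(OS(=O)(=O)c3ccc(C)cc3)c(OC)c2)[C@@H]1/C=C/c1ccc(OCc2ccccc2)c(OC)c1 | intermediate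
17 | O1‑methylene oxocarbenium ion of the trimethylsilyl ester of 14, triflate salt | C[Si](C)(C)OC(=O)[C@@H](/C=C/c1ccc(OCc2ccccc2)c(OC)c1)[C@H]([O+]=C)c1cc(OC)c(OS(=O)(=O)c2ccc(C)cc2)c(OC)c1.[O-]S(=O)(=O)C(F)(F)F | intermediate
18 | trimethylsilyl 2,3‑trans‑3,4‑cis‑oxolane‑3‑carboxylate carrying the 4‑benzyloxy‑3‑methoxybenzyl cation at C4, triflate salt | C[Si](C)(C)OC(=O)[C@@H]1[C@@H](c2cc(OC)c(OS(=O)(=O)c3ccc(C)cc3)c(OC)c2)OC[C@@H]1[CH+]c1ccc(OCc2ccccc2)c(OC)c1.[O-]S(=O)(=O)C(F)(F)F | intermediate
19 | (3S,3aR,6S,6aS)‑3‑(4‑benzyloxy‑3‑methoxyphenyl)‑6‑(3,5‑dimethoxy‑4‑tosyloxyphenyl)tetrahydro‑1H,3H‑furo[3,4‑c]furan‑1‑one | O=C1O[C@H](c3ccc(OCc4ccccc4)c(OC)c3)[C@H]2CO[C@H](c3cc(OC)c(OS(=O)(=O)c4ccc(C)cc4)c(OC)c3)[C@@H]12 | intermediate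
20 | (3S,3aR,6S,6aS)‑3‑(4‑hydroxy‑3‑methoxyphenyl)‑6‑(3,5‑dimethoxy‑4‑tosyloxyphenyl)tetrahydro‑1H,3H‑furo[3,4‑c]furan‑1‑one | O=C1O[C@H](c3ccc(O)c(OC)c3)[C@H]2CO[C@H](c3cc(OC)c(OS(=O)(=O)c4ccc(C)cc4)c(OC)c3)[C@@H]12 | intermediate
21 | (2S,3S,4R)‑2‑(3,5‑dimethoxy‑4‑tosyloxyphenyl)‑4‑(4‑hydroxy‑3‑methoxybenzyl)oxolane‑3‑carboxylic acid | OC(=O)[C@@H]1[C@@H](c2cc(OC)c(OS(=O)(=O)c3ccc(C)cc3)c(OC)c2)OC[C@@H]1Cc1ccc(O)c(OC)c1 | intermediate
22 | 4‑[(2S,3R,4R)‑3‑(hydroxymethyl)‑4‑(4‑hydroxy‑3‑methoxybenzyl)oxolan‑2‑yl]‑2,6‑dimethoxyphenyl 4‑methylbenzenesulfonate | OC[C@H]1[C@@H](Cc2ccc(O)c(OC)c2)CO[C@@H]1c1cc(OC)c(OS(=O)(=O)c2ccc(C)cc2)c(OC)c1 | intermediate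
23 | 4‑[(2S,3R,4R)‑3‑(hydroxymethyl)‑4‑(4‑hydroxy‑3‑methoxybenzyl)oxolan‑2‑yl]‑2,6‑dimethoxyphenol | OC[C@H]1[C@@H](Cc2ccc(O)c(OC)c2)CO[C@@H]1c1cc(OC)c(O)c(OC)c1 | intermediate
24 | (E)‑ferulic acid | COc1cc(/C=C/C(=O)O)ccc1O | starting material
25 | [(2S,3R,4R)‑2‑(4‑hydroxy‑3,5‑dimethoxyphenyl)‑4‑(4‑hydroxy‑3‑methoxybenzyl)oxolan‑3‑yl]methyl (E)‑3‑(4‑hydroxy‑3‑methoxyphenyl)prop‑2‑enoate | COc1cc(/C=C/C(=O)OC[C@H]2[C@@H](Cc3ccc(O)c(OC)c3)CO[C@@H]2c2cc(OC)c(O)c(OC)c2)ccc1O | target

## Step count and least certain steps

Total: 12 steps. Longest linear sequence: 11 steps (steps 1, 2, 3 and 5 to 12, from 1); step 4 is a one‑step side branch.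

**Step 8 (key step, proposed new method).**
- What may go wrong: the oxocarbenium ion may bond through the terminal styrene carbon in a 2‑oxonia‑Cope shift and then fragment to aldehyde 9 and an unsaturated acid. Attack on the other alkene face gives the cation trans to the carboxyl, which cannot lactonise and drains into proton loss, alkene migration toward C3 or oligomerisation of the electron‑rich styrene.

**Step 7.**
- What may go wrong: the acid catalyst may ionise the acetal as it forms, so that cyclisation starts uncontrolled at reflux, or it may protonate the styrene and lactonise the styrylacetic acid unit. Acetalisation of the hindered, deactivated benzylic alcohol may also be slow.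
- Fallback (from 14, back at 16): the O–CH2–O bridge is built by two substitutions under non‑acidic conditions, so that no oxocarbenium ion is generated. Chloromethyl chlorosulfate with NaHCO3 and Bu4NHSO4 in CH2Cl2–water gives the chloromethyl ester F1. NaI and iPr2NEt in acetonitrile then close the ring by intramolecular O‑alkylation of the benzylic alcohol to give 16.

**Step 9.**
- What may go wrong: hydrogenolysis may go on to the second benzylic C–O bond (C2–O1) and open the oxolane, or it may stop at the phenolic lactone.
- Fallback (from 19, back at 22): the lactone is opened by ionic hydrogenation instead of on the metal surface. Et3SiH and BF3·OEt2 in CH2Cl2 ionise only the p‑benzyloxybenzyl C–O bond and deliver hydride, giving the benzyl ether acid F2. BH3·SMe2 reduces it to the benzyl ether alcohol F3. A short hydrogenolysis over Pd/C in EtOAc, which only has to cleave the aryl benzyl ether, gives 22.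

**Step 12.**
- What may go wrong: a phenoxide may compete as the nucleophile and be O‑alkylated by the activated alcohol, and ferulic acid may self‑condense through its own phenol.
- Fallback (from 23 and 24, back at 25): the phenols are masked so that an ordinary carbodiimide esterification can be used.
  - Allyl bromide and K2CO3 in acetone alkylate only the two phenols of 23 and give the bis(allyl ether) F4.
  - The same reagents convert 24 into allyl 4‑O‑allylferulate F5, whose allyl ester is saponified with LiOH to 4‑O‑allylferulic acid F6.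
  - Steglich esterification (EDC·HCl, DMAP, CH2Cl2) of F4 with F6 gives the tris(allyl) ester F7.
  - Pd(PPh3)4 with morpholine removes the three allyl groups (Tsuji–Trost deallylation) under conditions that leave the cinnamate untouched and gives 25.

## Further compounds

F1 | step 7 | chloromethyl (2S,3S)‑2‑[(E)‑2‑(4‑benzyloxy‑3‑methoxyphenyl)ethenyl]‑3‑hydroxy‑3‑(3,5‑dimethoxy‑4‑tosyloxyphenyl)propanoate | ClCOC(=O)[C@@H](/C=C/c1ccc(OCc2ccccc2)c(OC)c1)[C@H](O)c1cc(OC)c(OS(=O)(=O)c2ccc(C)cc2)c(OC)c1
F2 | step 9 | (2S,3S,4R)‑4‑(4‑benzyloxy‑3‑methoxybenzyl)‑2‑(3,5‑dimethoxy‑4‑tosyloxyphenyl)oxolane‑3‑carboxylic acid | OC(=O)[C@@H]1[C@@H](c2cc(OC)c(OS(=O)(=O)c3ccc(C)cc3)c(OC)c2)OC[C@@H]1Cc1ccc(OCc2ccccc2)c(OC)c1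
F3 | step 9 | 4‑[(2S,3R,4R)‑4‑(4‑benzyloxy‑3‑methoxybenzyl)‑3‑(hydroxymethyl)oxolan‑2‑yl]‑2,6‑dimethoxyphenyl 4‑methylbenzenesulfonate | OC[C@H]1[C@@H](Cc2ccc(OCc3ccccc3)c(OC)c2)CO[C@@H]1c1cc(OC)c(OS(=O)(=O)c2ccc(C)cc2)c(OC)c1
F4 | step 12 | [(2S,3R,4R)‑2‑(4‑allyloxy‑3,5‑dimethoxyphenyl)‑4‑(4‑allyloxy‑3‑methoxybenzyl)oxolan‑3‑yl]methanol | OC[C@H]1[C@@H](Cc2ccc(OCC=C)c(OC)c2)CO[C@@H]1c1cc(OC)c(OCC=C)c(OC)c1
F5 | step 12 | allyl (E)‑3‑(4‑allyloxy‑3‑methoxyphenyl)prop‑2‑enoate | C=CCOC(=O)/C=C/c1ccc(OCC=C)c(OC)c1
F6 | step 12 | (E)‑3‑(4‑allyloxy‑3‑methoxyphenyl)prop‑2‑enoic acid | OC(=O)/C=C/c1ccc(OCC=C)c(OC)c1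
F7 | step 12 | [(2S,3R,4R)‑2‑(4‑allyloxy‑3,5‑dimethoxyphenyl)‑4‑(4‑allyloxy‑3‑methoxybenzyl)oxolan‑3‑yl]methyl (E)‑3‑(4‑allyloxy‑3‑methoxyphenyl)prop‑2‑enoate | COc1cc(/C=C/C(=O)OC[C@H]2[C@@H](Cc3ccc(OCC=C)c(OC)c3)CO[C@@H]2c2cc(OC)c(OCC=C)c(OC)c2)ccc1OCC=C
A1 | alternative 1 | tetrasubstituted ene‑diol with the aryl carbinol and the free CH2OH cis on the alkene, phenols as TIPS ethers, second CH2O as TBS ether | OC/C(Cc1ccc(O[Si](C(C)C)(C(C)C)C(C)C)c(OC)c1)=C(/CO[Si](C)(C)C(C)(C)C)[C@@H](O)c1cc(OC)c(O[Si](C(C)C)(C(C)C)C(C)C)c(OC)c1
A2 | alternative 1 | 4‑(tert‑butyldimethylsilyloxy)but‑2‑yn‑1‑ol | OCC#CCO[Si](C)(C)C(C)(C)C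
A3 | alternative 1 | (3‑methoxy‑4‑triisopropylsilyloxybenzyl)magnesium chloride | COc1cc(C[Mg]Cl)ccc1O[Si](C(C)C)(C(C)C)C(C)C
A4 | alternative 1 | 3,5‑dimethoxy‑4‑(triisopropylsilyloxy)benzaldehyde | COc1cc(C=O)cc(OC)c1O[Si](C(C)C)(C(C)C)C(C)C
A5 | alternative 2 | bis‑TBS oxolane core with free primary alcohol | OC[C@H]1[C@@H](Cc2ccc(O[Si](C)(C)C(C)(C)C)c(OC)c2)CO[C@@H]1c1cc(OC)c(O[Si](C)(C)C(C)(C)C)c(OC)c1
A6 | alternative 2 | (E)‑coniferyl ether of the syringyl oxiranyl carbinol, both phenols as TBS ethers, either oxirane epimer | COc1cc([C@@H](OC/C=C/c2ccc(O[Si](C)(C)C(C)(C)C)c(OC)c2)C2CO2)cc(OC)c1O[Si](C)(C)C(C)(C)C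
A7 | alternative 3 | bis‑TIPS diaryl furofuranone | O=C1O[C@H](c3ccc(O[Si](C(C)C)(C(C)C)C(C)C)c(OC)c3)[C@H]2CO[C@H](c3cc(OC)c(O[Si](C(C)C)(C(C)C)C(C)C)c(OC)c3)[C@@H]12
A8 | alternative 3 | trans‑5‑aryl‑4‑(aryloxymethyl‑type benzyl ether)‑3‑diazo‑γ‑butyrolactone, both phenols as TIPS ethers | O=C1O[C@H](c2ccc(O[Si](C(C)C)(C(C)C)C(C)C)c(OC)c2)[C@@H](COCc2cc(OC)c(O[Si](C(C)C)(C(C)C)C(C)C)c(OC)c2)C1=[N+]=[N-]
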